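All runs come from a simulation for an exercise; noise was put on by code.

Late in the autumn run, the curve of G says more than its start. Here G meets L and becomes J, and J turns into D, so take one molecule of G still present and ask its chance per minute of being hit. In the autumn run, the logarithm of G drops by 0.0144 min⁻¹ between the last two readings; this reading is the late hit rate, a pseudo-first-order constant.

| setting | autumn | noon | winter | amber | green |
|---|---|---|---|---|---|
| G | 44 mM | 44 mM | 44 mM | 44 mM | 44 mM |
| L | 86 mM | 130 mM | 260 mM | 88.0 mM | 220 mM |
| Z | 44 mM | 44 mM | 44 mM | 44.0 mM | 44.0 mM |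
| remark | run made earlier | run made earlier | run made earlier |  |  |
| time |  |  |  | 40 min | 40 min |

| run | time / min | G / % | D / % | J / % |
|---|---|---|---|---|
| autumn | 6.00 | 81.4 | 1.7 | 16.5 |
| autumn | 12.0 | 70.2 | 5.7 | 23.9 |
| autumn | 15.0 | 66.1 | 7.7 | 25.6 |
| autumn | 25.0 | 56.1 | 16.4 | 27.7 |
| autumn | 30.0 | 52.2 | 20.5 | 27.0 |
| noon | 2.50 | 86.3 | 0.6 | 12.7 |
| noon | 4.00 | 80.3 | 1.5 | 18.7 |
| noon | 8.00 | 66.8 | 4.3 | 28.9 |
| noon | 15.0 | 51.3 | 11.3 | 37.1 |
| noon | 30.0 | 32.3 | 28.7 | 37.9 |
| winter | 2.50 | 74.5 | 1.5 | 24.4 |
| winter | 8.00 | 42.8 | 7.3 | 49.6 |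
| winter | 12.0 | 29.2 | 14.3 | 56.0 |
| winter | 20.0 | 14.7 | 28.6 | 57.0 |
| winter | 30.0 | 6.0 | 44.8 | 49.1 |

(scatter of a reading: 0.3 percentage points)

1. which of these there is most of at the end, counted by the G in it, amber (D / G / J)
2. which of these there is most of at the end, counted by the G in it, green (D / G / J)
3. how much there is at the end of the one of these that leads, in percent of the G charged: amber
4. how much there is at the end of the one of these that leads, in percent of the G charged: green

Two chemists argue over amber, which is autumn with 2.00 mM more L, read later. The first says L stands at twice the G charged and is spent on G, one for one. Taking the start of autumn, 0.0343 min⁻¹ at 86 mM of L, the second-order law leaves G at 32.9% in amber.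

The second answers that autumn's hit rate fell by a factor of 2.38, while G had used 21.0 mM of L, a factor of 1.32. So L also goes elsewhere, perhaps to Z. Carrying the hit rate from autumn's last G over the remaining time gives G at 45.2% in amber. With J near autumn's 27.0%, D holds about 27.8%, so G leads.

The second grants the first the rich end: in the winter run the hit rate fell by a factor of only 1.31.

For green, the second reads J turning to D in winter at 0.0305 min⁻¹. Interpolating noon and winter by L at 30.0 min gives D 39.8% and J 45.7%. So D reaches 53.8%, more than the 46.2% left for G and J together.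

The forecast sides with the second: G at 45% in amber, since “L is nearly starved”, and D at 55% in green.

The simulation gives G 45.3%, D 29.1% and J 25.7% in amber, and D 54.8%, J 39.8% and G 5.35% in green, so G in amber stands above the first chemist's figure.

    G + L → J + E (k = 0.00820 M⁻¹ s⁻¹)
    J → D (k = 5.10 × 10⁻⁴ s⁻¹)
    L + Z → Q (k = 0.0260 M⁻¹ s⁻¹)

At 5.49 min in amber, L is used by the step with Z 2.1 times as fast as by the step with G, and at the end Z stands at 8.09% of its charge and L at 26.7%. Held at the hit rate of 0.0144 min⁻¹, amber read at 150 min would have G at 9.27%, but that flask shows 20.9%, with D leading at 73.6% and L down to 10.8% of its charge.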